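**Retrosynthetic overview**

1. The target comes from aldehyde acid 32 by α-methylenation. 32 comes from C4 alcohol 17 and dienoic acid 29 (Yamaguchi esterification, then acid deprotection); 29 is built by auxiliary-controlled methylation and two Wittig olefinations.
2. The C4 oxygen and the C3=C3a enone come together from β,γ-enone 15 (vinylogous Rubottom oxidation). C7 is set by conjugate reduction of the C6=C7 enoate 13.
3. Ring B is closed by an intramolecular Diels–Alder reaction of propiolate 10, which forms C5–C6 and C7–C7a. The enabling feature: the oxygen on C2 of ring A and the carboxyl carbon on C7 are linked through C1–C7a–C7, so they can be tied as a six-membered lactone that holds C6≡C7 under the vinylcyclopentene diene C5=C4–C3a=C7a.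
4. Diene 8 comes from (R)-4-silyloxycyclopentenone 1 by α-methylation, anti conjugate addition with enol triflation, and Stille vinylation.
5. Ring order: ring A (purchased cyclopentenone), then ring B and the temporary lactone ring C together (step 7), then ring C is opened (step 8).

Key step: step 7

Remarks on the chemistry: core atoms are numbered as in the indene skeleton of the target (C1 side chain, C2 ketone, C3, C3a, C4 acyloxy, C5, C6, C7 carboxyl, C7a methyl). The acyl chain is (6R) as drawn, the enantiomer of the chiral-pool 2-methylbutyl unit, so it is made by auxiliary-controlled methylation.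

**Route**

Step 1
Reactants: 1 (R)-4-[(tert-butyldimethylsilyl)oxy]cyclopent-2-en-1-one
Product: 2 (R)-4-[(tert-butyldimethylsilyl)oxy]-2-iodocyclopent-2-en-1-one
Conditions: I2, pyridine, CH2Cl2, 0 °C → rt
Reagents that add atoms: iodine, II
Why: α-Iodination of an enone by pyridine conjugate addition, iodination of the enolate and elimination should leave the silyloxy stereocentre untouched.

Step 2
Reactants: 2 (R)-4-[(tert-butyldimethylsilyl)oxy]-2-iodocyclopent-2-en-1-one
Product: 3 (R)-4-[(tert-butyldimethylsilyl)oxy]-2-methylcyclopent-2-en-1-one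
Conditions: SnMe4, PdCl2(PhCN)2 (cat.), AsPh3, CuI (cat.), N-methylpyrrolidone, 60 °C
Reagents that add atoms: tetramethylstannane, C[Sn](C)(C)C
Why: Stille coupling of an α-iodoenone runs under neutral conditions, so β-elimination of the silyloxy group should be avoided.

Step 3
Reactants: 3 (R)-4-[(tert-butyldimethylsilyl)oxy]-2-methylcyclopent-2-en-1-one; 4 [2-(1,3-dioxolan-2-yl)ethyl]magnesium bromide
Product: 6 (3R,4R)-4-[(tert-butyldimethylsilyl)oxy]-3-[2-(1,3-dioxolan-2-yl)ethyl]-2-methylcyclopent-1-en-1-yl trifluoromethanesulfonate, via bromomagnesium enolate 5 (not isolated)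
Conditions: CuBr·SMe2 (cat.), THF, −78 → −40 °C; then N-(5-chloropyridin-2-yl)bis(trifluoromethanesulfonyl)imide, −78 → 0 °C
Reagents that add atoms: N-(5-chloropyridin-2-yl)-1,1,1-trifluoro-N-(trifluoromethylsulfonyl)methanesulfonamide, O=S(=O)(N(c1ccc(Cl)cn1)S(=O)(=O)C(F)(F)F)C(F)(F)F
Why: Copper-catalysed conjugate addition of the Grignard reagent anti to the adjacent silyloxy group (prostaglandin-type 1,2-induction) should set C1 trans to the C2 oxygen, and O-triflation of the regiodefined enolate fixes the tetrasubstituted C3a=C7a double bond.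

Step 4
Reactants: 6 (3R,4R)-4-[(tert-butyldimethylsilyl)oxy]-3-[2-(1,3-dioxolan-2-yl)ethyl]-2-methylcyclopent-1-en-1-yl trifluoromethanesulfonate
Product: 7 tert-butyl({(1R,2R)-2-[2-(1,3-dioxolan-2-yl)ethyl]-3-methyl-4-vinylcyclopent-3-en-1-yl}oxy)dimethylsilane
Conditions: tributyl(vinyl)stannane, Pd(PPh3)4 (cat.), LiCl, THF, 65 °C
Reagents that add atoms: tributyl(vinyl)stannane, C=C[Sn](CCCC)(CCCC)CCCC
Why: Stille coupling of a cyclic enol triflate with a vinylstannane is reliable and should give the 2-methyl-1-vinylcyclopentene diene without touching either stereocentre.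

Step 5
Reactants: 7 tert-butyl({(1R,2R)-2-[2-(1,3-dioxolan-2-yl)ethyl]-3-methyl-4-vinylcyclopent-3-en-1-yl}oxy)dimethylsilane
Product: 8 (1R,2R)-2-[2-(1,3-dioxolan-2-yl)ethyl]-3-methyl-4-vinylcyclopent-3-en-1-ol
Conditions: Bu4NF, THF, 0 °C → rt
Reagents that add atoms: none
Why: Fluoride desilylation is neutral to the acid-sensitive diene and the acetal.

Step 6
Reactants: 8 (1R,2R)-2-[2-(1,3-dioxolan-2-yl)ethyl]-3-methyl-4-vinylcyclopent-3-en-1-ol; 9 propiolic acid
Product: 10 (1R,2R)-2-[2-(1,3-dioxolan-2-yl)ethyl]-3-methyl-4-vinylcyclopent-3-en-1-yl prop-2-ynoate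
Conditions: DCC, DMAP (cat.), CH2Cl2, −20 → 0 °C
Reagents that add atoms: none
Why: Steglich esterification acylates the oxygen only, so the carbinol configuration that will steer the cycloaddition is retained.

Step 7
Reactants: 10 (1R,2R)-2-[2-(1,3-dioxolan-2-yl)ethyl]-3-methyl-4-vinylcyclopent-3-en-1-yl prop-2-ynoate
Product: 11 (1R,2R,7aR)-1-[2-(1,3-dioxolan-2-yl)ethyl]-2-hydroxy-7a-methyl-2,3,5,7a-tetrahydro-1H-indene-7-carboxylic acid 7,2-lactone (lactone bridge on the face opposite to the 7a-methyl group and the C1 side chain)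
Conditions: toluene (0.01 M), 2,6-di-tert-butyl-4-methylphenol (cat.), 130 °C, sealed tube
Reagents that add atoms: none
Why: A thermal, concerted, suprafacial [4+2] cycloaddition of the tethered propiolate (C6≡C7) onto the s-cis diene C5=C4–C3a=C7a forms C5–C6 and C7–C7a together; the closest known reaction type is the intramolecular Diels–Alder reaction of alkynoate esters of cycloalkenols that carry a 2-methyl-1-vinylcycloalkene, used to build angular-methyl quaternary carbons of decalin terpenoids inside fused lactones. Ring B (a cyclohexa-1,4-diene) closes as the [4+2] ring, and the temporary lactone ring C closes as a six-membered ring through the new C7–C7a bond (four-atom tether C1–C2–O–C(=O)), bridging ring A as a 2-oxabicyclo[3.2.1]octenone. The only new stereocentre, quaternary C7a, is controlled by the tether: the alkyne can reach C7a only from the ring face that carries the C2 oxygen, which is anti to the C1 side chain, so the methyl group should end up cis to that side chain as in the target. Regiochemistry (carboxyl carbon C7 next to C7a) is enforced by the tether and agrees with the electronic "ortho" preference of the disubstituted diene terminus, while the alkyne dienophile removes the endo/exo question and leaves C7 to be set in step 9. The cycloaddition has to outrun the [1,5]-hydrogen shift of the Z-methyl diene and polymerisation of the propiolate, which high dilution, a radical inhibitor and the entropic advantage of the tether should secure.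

Step 8
Reactants: 11 tricyclic lactone (as named in step 7)
Product: 13 4-methoxybenzyl (1R,2R,7aR)-1-[2-(1,3-dioxolan-2-yl)ethyl]-2-hydroxy-7a-methyl-2,3,5,7a-tetrahydro-1H-indene-7-carboxylate, via lithium carboxylate 12 (not isolated)
Conditions: LiOH·H2O, THF–H2O, 0 °C → rt; evaporate; then 4-methoxybenzyl chloride, NaI (cat.), DMF, rt
Reagents that add atoms: lithium hydroxide, [Li+].[OH-]; 4-methoxybenzyl chloride, COc1ccc(CCl)cc1
Why: Saponification opens the strained bridged lactone irreversibly to a carboxylate that is not a Michael acceptor for the freed C2 hydroxyl, and SN2 O-alkylation of that carboxylate installs an acid-labile ester.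

Step 9
Reactants: 13 4-methoxybenzyl (1R,2R,7aR)-1-[2-(1,3-dioxolan-2-yl)ethyl]-2-hydroxy-7a-methyl-2,3,5,7a-tetrahydro-1H-indene-7-carboxylate
Product: 14 4-methoxybenzyl (1R,2R,7R,7aS)-1-[2-(1,3-dioxolan-2-yl)ethyl]-2-hydroxy-7a-methyl-2,3,5,6,7,7a-hexahydro-1H-indene-7-carboxylate
Conditions: Cu(OAc)2·H2O (5 mol%), 1,2-bis(diphenylphosphino)benzene (5 mol%), (EtO)2MeSiH, t-BuOH, toluene, 0 °C → rt; then aq. NH4F
Reagents that add atoms: none
Why: Copper hydride conjugate reduction delivers hydride only to C6 of the enoate (the isolated C3a=C4 alkene is inert), and kinetic protonation of the copper enolate by the bulky alcohol should occur on the face anti to the adjacent angular methyl and the C1 side chain (as in protonation of steroidal 17(20)-enolates anti to the C18 methyl), giving the 7R ester cis to the methyl group.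

Step 10
Reactants: 14 4-methoxybenzyl (1R,2R,7R,7aS)-1-[2-(1,3-dioxolan-2-yl)ethyl]-2-hydroxy-7a-methyl-2,3,5,6,7,7a-hexahydro-1H-indene-7-carboxylate
Product: 15 4-methoxybenzyl (1R,7R,7aS)-1-[2-(1,3-dioxolan-2-yl)ethyl]-7a-methyl-2-oxo-2,3,5,6,7,7a-hexahydro-1H-indene-7-carboxylate
Conditions: DMP, NaHCO3, CH2Cl2, 0 °C → rt
Reagents that add atoms: none
Why: Buffered Dess–Martin oxidation is non-enolising, so the β,γ-unsaturated ketone should form without epimerisation at C1 or C7 and without double-bond migration.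

Step 11
Reactants: 15 4-methoxybenzyl (1R,7R,7aS)-1-[2-(1,3-dioxolan-2-yl)ethyl]-7a-methyl-2-oxo-2,3,5,6,7,7a-hexahydro-1H-indene-7-carboxylate
Product: 17 4-methoxybenzyl (1R,4S,7R,7aS)-1-[2-(1,3-dioxolan-2-yl)ethyl]-4-hydroxy-7a-methyl-2-oxo-2,4,5,6,7,7a-hexahydro-1H-indene-7-carboxylate, via trimethylsilyl dienol ether 16 (not isolated)
Conditions: LiN(SiMe3)2, Me3SiCl (premixed), THF, −78 °C; evaporate; then mCPBA, NaHCO3, CH2Cl2, −40 → 0 °C; AcOH–THF–H2O work-up
Reagents that add atoms: chlorotrimethylsilane (silyl group of 16 only), C[Si](C)(C)Cl; 3-chloroperbenzoic acid, OOC(=O)c1cccc(Cl)c1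
Why: Kinetic deprotonation at the doubly activated C3 gives the linear silyl dienol ether, and its vinylogous Rubottom oxidation should attack the γ-carbon C4 axially on the face syn to the angular methyl (as in 6β-hydroxylation of steroidal 3,5-dienol ethers), setting the C4 oxygen and the C3=C3a enone in one operation.

Step 12
Reactants: 18 (R)-4-benzyloxazolidin-2-one; 19 butanoyl chloride
Product: 20 (R)-4-benzyl-3-butanoyloxazolidin-2-one
Conditions: Et3N, DMAP (cat.), CH2Cl2, 0 °C → rt
Reagents that add atoms: none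
Why: N-Acylation of the oxazolidinone under amine/DMAP catalysis is a standard entry to the imide for Evans alkylation.

Step 13
Reactants: 20 (R)-4-benzyl-3-butanoyloxazolidin-2-one
Product: 22 (R)-4-benzyl-3-[(2R)-2-methylbutanoyl]oxazolidin-2-one, via sodium Z-enolate 21 (not isolated)
Conditions: NaN(SiMe3)2, THF, −78 °C; then MeI, −78 °C
Reagents that add atoms: sodium bis(trimethylsilyl)amide (sodium of 21 only), [Na+].C[Si](C)(C)[N-][Si](C)(C)C; iodomethane, CI
Why: Evans asymmetric alkylation: the chelated Z-enolate is methylated on the face opposite to the benzyl group, which for the (R)-auxiliary should give the (2R) centre.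

Step 14
Reactants: 22 (R)-4-benzyl-3-[(2R)-2-methylbutanoyl]oxazolidin-2-one
Product: 23 (R)-2-methylbutan-1-ol
Conditions: LiBH4, MeOH (1 equiv), Et2O, 0 °C; then aq. NaOH
Reagents that add atoms: none
Why: Reductive cleavage of the imide with borohydride does not enolise the α-centre, so the alcohol should keep its configuration and the auxiliary is recovered.

Step 15
Reactants: 23 (R)-2-methylbutan-1-ol
Product: 25 ethyl (2E,4R)-2,4-dimethylhex-2-enoate, via (R)-2-methylbutanal 24 (not isolated)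
Conditions: DMP, NaHCO3, CH2Cl2, 0 °C → rt; then Ph3P=C(CH3)CO2Et, rt
Reagents that add atoms: ethyl 2-(triphenylphosphoranylidene)propanoate, CCOC(=O)C(C)=P(c1ccccc1)(c1ccccc1)c1ccccc1
Why: One-pot Dess–Martin oxidation and Wittig olefination traps the volatile, epimerisable aldehyde at once, and the stabilised ylide should give the E-trisubstituted enoate.

Step 16
Reactants: 25 ethyl (2E,4R)-2,4-dimethylhex-2-enoate
Product: 26 (2E,4R)-2,4-dimethylhex-2-en-1-ol
Conditions: i-Bu2AlH, CH2Cl2, −78 °C; aq. Rochelle salt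
Reagents that add atoms: none
Why: 1,2-Reduction of an enoate with DIBAL-H gives the allylic alcohol without touching the alkene geometry.

Step 17
Reactants: 26 (2E,4R)-2,4-dimethylhex-2-en-1-ol
Product: 28 methyl (2E,4E,6R)-4,6-dimethylocta-2,4-dienoate, via enal 27 (not isolated)
Conditions: MnO2 (activated), Ph3P=CHCO2Me, CH2Cl2, rt → 40 °C
Reagents that add atoms: methyl 2-(triphenylphosphoranylidene)acetate, COC(=O)C=P(c1ccccc1)(c1ccccc1)c1ccccc1
Why: Tandem allylic oxidation and Wittig olefination with a stabilised ylide should give the (2E,4E)-dienoate directly.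

Step 18
Reactants: 28 methyl (2E,4E,6R)-4,6-dimethylocta-2,4-dienoate
Product: 29 (2E,4E,6R)-4,6-dimethylocta-2,4-dienoic acid
Conditions: LiOH, THF–MeOH–H2O, rt; then 1 M HCl
Reagents that add atoms: lithium hydroxide, [Li+].[OH-]
Why: Saponification of an unhindered methyl dienoate leaves the remote C6 stereocentre and the diene geometry intact.

Step 19
Reactants: 17 4-methoxybenzyl (1R,4S,7R,7aS)-1-[2-(1,3-dioxolan-2-yl)ethyl]-4-hydroxy-7a-methyl-2-oxo-2,4,5,6,7,7a-hexahydro-1H-indene-7-carboxylate; 29 (2E,4E,6R)-4,6-dimethylocta-2,4-dienoic acid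
Product: 31 4-methoxybenzyl (1R,4S,7R,7aS)-4-{[(2E,4E,6R)-4,6-dimethylocta-2,4-dienoyl]oxy}-1-[2-(1,3-dioxolan-2-yl)ethyl]-7a-methyl-2-oxo-2,4,5,6,7,7a-hexahydro-1H-indene-7-carboxylate, via mixed anhydride 30 (not isolated)
Conditions: 2,4,6-Cl3C6H2COCl, Et3N, toluene, rt; then 17, DMAP, toluene, rt
Reagents that add atoms: 2,4,6-trichlorobenzoyl chloride (acyl group of 30 only), O=C(Cl)c1c(Cl)cc(Cl)cc1Cl
Why: Yamaguchi esterification acylates hindered secondary alcohols at oxygen with retention at C4, under conditions too mild to enolise C1 or C7.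

Step 20
Reactants: 31 (as named in step 19)
Product: 32 (1R,4S,7R,7aS)-4-{[(2E,4E,6R)-4,6-dimethylocta-2,4-dienoyl]oxy}-7a-methyl-2-oxo-1-(3-oxopropyl)-2,4,5,6,7,7a-hexahydro-1H-indene-7-carboxylic acid
Conditions: CF3CO2H–CH2Cl2–H2O, 0 °C → rt
Reagents that add atoms: water, O
Why: Aqueous acid cleaves the 4-methoxybenzyl ester by ionisation and hydrolyses the dioxolane, while the C4 allylic ester, deactivated towards ionisation by the enone, and the dienoate should survive.

Step 21
Reactants: 32 (as named in step 20)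
Product: 33 (1R,4S,7R,7aS)-4-{[(2E,4E,6R)-4,6-dimethylocta-2,4-dienoyl]oxy}-1-(2-formylprop-2-en-1-yl)-7a-methyl-2-oxo-2,4,5,6,7,7a-hexahydro-1H-indene-7-carboxylic acid (target)
Conditions: 37% aq. CH2O, pyrrolidine (20 mol%), EtCO2H (20 mol%), i-PrOH, 45 °C
Reagents that add atoms: formaldehyde, C=O
Why: Amine-catalysed Mannich condensation and elimination (organocatalytic α-methylenation) acts only on the aldehyde, because the ketone α-carbons are tertiary or vinylic, and the reactive α-methylene aldehyde is therefore made last.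

**Compound list**

1 | (R)-4-[(tert-butyldimethylsilyl)oxy]cyclopent-2-en-1-one | O=C1C=C[C@H](O[Si](C)(C)C(C)(C)C)C1 | starting material
2 | (R)-4-[(tert-butyldimethylsilyl)oxy]-2-iodocyclopent-2-en-1-one | O=C1C(I)=C[C@H](O[Si](C)(C)C(C)(C)C)C1 | intermediate
3 | (R)-4-[(tert-butyldimethylsilyl)oxy]-2-methylcyclopent-2-en-1-one | O=C1C(C)=C[C@H](O[Si](C)(C)C(C)(C)C)C1 | intermediate
4 | [2-(1,3-dioxolan-2-yl)ethyl]magnesium bromide | Br[Mg]CCC1OCCO1 | starting material
5 | bromomagnesium (3R,4R)-4-[(tert-butyldimethylsilyl)oxy]-3-[2-(1,3-dioxolan-2-yl)ethyl]-2-methylcyclopent-1-en-1-olate | CC1=C(O[Mg]Br)C[C@@H](O[Si](C)(C)C(C)(C)C)[C@@H]1CCC2OCCO2 | intermediate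
6 | (3R,4R)-4-[(tert-butyldimethylsilyl)oxy]-3-[2-(1,3-dioxolan-2-yl)ethyl]-2-methylcyclopent-1-en-1-yl trifluoromethanesulfonate | CC1=C(OS(=O)(=O)C(F)(F)F)C[C@@H](O[Si](C)(C)C(C)(C)C)[C@@H]1CCC2OCCO2 | intermediate
7 | tert-butyl({(1R,2R)-2-[2-(1,3-dioxolan-2-yl)ethyl]-3-methyl-4-vinylcyclopent-3-en-1-yl}oxy)dimethylsilane | CC1=C(C=C)C[C@@H](O[Si](C)(C)C(C)(C)C)[C@@H]1CCC2OCCO2 | intermediate
8 | (1R,2R)-2-[2-(1,3-dioxolan-2-yl)ethyl]-3-methyl-4-vinylcyclopent-3-en-1-ol | CC1=C(C=C)C[C@@H](O)[C@@H]1CCC2OCCO2 | intermediate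
9 | propiolic acid | C#CC(=O)O | starting material
10 | (1R,2R)-2-[2-(1,3-dioxolan-2-yl)ethyl]-3-methyl-4-vinylcyclopent-3-en-1-yl prop-2-ynoate | CC1=C(C=C)C[C@@H](OC(=O)C#C)[C@@H]1CCC2OCCO2 | intermediate
11 | (1R,2R,7aR)-1-[2-(1,3-dioxolan-2-yl)ethyl]-2-hydroxy-7a-methyl-2,3,5,7a-tetrahydro-1H-indene-7-carboxylic acid 7,2-lactone | C[C@]12[C@@H](CCC3OCCO3)[C@@H]4OC(=O)C1=CCC=C2C4 | intermediate
12 | lithium (1R,2R,7aR)-1-[2-(1,3-dioxolan-2-yl)ethyl]-2-hydroxy-7a-methyl-2,3,5,7a-tetrahydro-1H-indene-7-carboxylate | [Li+].[O-]C(=O)C1=CCC=C2C[C@@H](O)[C@H](CCC3OCCO3)[C@@]12C | intermediate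
13 | 4-methoxybenzyl (1R,2R,7aR)-1-[2-(1,3-dioxolan-2-yl)ethyl]-2-hydroxy-7a-methyl-2,3,5,7a-tetrahydro-1H-indene-7-carboxylate | COc1ccc(COC(=O)C2=CCC=C3C[C@@H](O)[C@H](CCC4OCCO4)[C@@]23C)cc1 | intermediate
14 | 4-methoxybenzyl (1R,2R,7R,7aS)-1-[2-(1,3-dioxolan-2-yl)ethyl]-2-hydroxy-7a-methyl-2,3,5,6,7,7a-hexahydro-1H-indene-7-carboxylate | COc1ccc(COC(=O)[C@@H]2CCC=C3C[C@@H](O)[C@H](CCC4OCCO4)[C@@]23C)cc1 | intermediate
15 | 4-methoxybenzyl (1R,7R,7aS)-1-[2-(1,3-dioxolan-2-yl)ethyl]-7a-methyl-2-oxo-2,3,5,6,7,7a-hexahydro-1H-indene-7-carboxylate | COc1ccc(COC(=O)[C@@H]2CCC=C3CC(=O)[C@H](CCC4OCCO4)[C@@]23C)cc1 | intermediate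
16 | 4-methoxybenzyl (1R,7R,7aS)-1-[2-(1,3-dioxolan-2-yl)ethyl]-7a-methyl-2-[(trimethylsilyl)oxy]-5,6,7,7a-tetrahydro-1H-indene-7-carboxylate | COc1ccc(COC(=O)[C@@H]2CCC=C3C=C(O[Si](C)(C)C)[C@H](CCC4OCCO4)[C@@]23C)cc1 | intermediate
17 | 4-methoxybenzyl (1R,4S,7R,7aS)-1-[2-(1,3-dioxolan-2-yl)ethyl]-4-hydroxy-7a-methyl-2-oxo-2,4,5,6,7,7a-hexahydro-1H-indene-7-carboxylate | COc1ccc(COC(=O)[C@@H]2CC[C@H](O)C3=CC(=O)[C@H](CCC4OCCO4)[C@@]23C)cc1 | intermediate
18 | (R)-4-benzyloxazolidin-2-one | O=C1N[C@H](Cc2ccccc2)CO1 | starting material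
19 | butanoyl chloride | CCCC(Cl)=O | starting material
20 | (R)-4-benzyl-3-butanoyloxazolidin-2-one | CCCC(=O)N1[C@H](Cc2ccccc2)COC1=O | intermediate
21 | sodium (Z)-enolate of 20 | [Na+].CC/C=C(\[O-])N1[C@H](Cc2ccccc2)COC1=O | intermediate
22 | (R)-4-benzyl-3-[(2R)-2-methylbutanoyl]oxazolidin-2-one | CC[C@@H](C)C(=O)N1[C@H](Cc2ccccc2)COC1=O | intermediate
23 | (R)-2-methylbutan-1-ol | CC[C@@H](C)CO | intermediate
24 | (R)-2-methylbutanal | CC[C@@H](C)C=O | intermediate
25 | ethyl (2E,4R)-2,4-dimethylhex-2-enoate | CC[C@@H](C)/C=C(\C)C(=O)OCC | intermediate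
26 | (2E,4R)-2,4-dimethylhex-2-en-1-ol | CC[C@@H](C)/C=C(\C)CO | intermediate
27 | (2E,4R)-2,4-dimethylhex-2-enal | CC[C@@H](C)/C=C(\C)C=O | intermediate
28 | methyl (2E,4E,6R)-4,6-dimethylocta-2,4-dienoate | CC[C@@H](C)/C=C(\C)/C=C/C(=O)OC | intermediate
29 | (2E,4E,6R)-4,6-dimethylocta-2,4-dienoic acid | CC[C@@H](C)/C=C(\C)/C=C/C(=O)O | intermediate
30 | (2E,4E,6R)-4,6-dimethylocta-2,4-dienoic 2,4,6-trichlorobenzoic anhydride | CC[C@@H](C)/C=C(\C)/C=C/C(=O)OC(=O)c1c(Cl)cc(Cl)cc1Cl | intermediate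
31 | 4-methoxybenzyl (1R,4S,7R,7aS)-4-{[(2E,4E,6R)-4,6-dimethylocta-2,4-dienoyl]oxy}-1-[2-(1,3-dioxolan-2-yl)ethyl]-7a-methyl-2-oxo-2,4,5,6,7,7a-hexahydro-1H-indene-7-carboxylate | COc1ccc(COC(=O)[C@@H]2CC[C@H](OC(=O)/C=C/C(C)=C/[C@H](C)CC)C3=CC(=O)[C@H](CCC4OCCO4)[C@@]23C)cc1 | intermediate
32 | (1R,4S,7R,7aS)-4-{[(2E,4E,6R)-4,6-dimethylocta-2,4-dienoyl]oxy}-7a-methyl-2-oxo-1-(3-oxopropyl)-2,4,5,6,7,7a-hexahydro-1H-indene-7-carboxylic acid | OC(=O)[C@@H]1CC[C@H](OC(=O)/C=C/C(C)=C/[C@H](C)CC)C2=CC(=O)[C@H](CCC=O)[C@@]12C | intermediate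
33 | (1R,4S,7R,7aS)-4-{[(2E,4E,6R)-4,6-dimethylocta-2,4-dienoyl]oxy}-1-(2-formylprop-2-en-1-yl)-7a-methyl-2-oxo-2,4,5,6,7,7a-hexahydro-1H-indene-7-carboxylic acid | OC(=O)[C@@H]1CC[C@H](OC(=O)/C=C/C(C)=C/[C@H](C)CC)C2=CC(=O)[C@H](CC(=C)C=O)[C@@]12C | target

**Step count and risks**

Total step count: 21. Longest linear sequence: 14 steps (steps 1–11 and 19–21, from enone 1).

The three steps most likely to fail:

Step 7. The cycloaddition may be outrun by [1,5]-hydrogen shift of the Z-methyl diene or by polymerisation of the propiolate, because the transition state has to hold the ester in its s-cis form inside a bridged lactone. The fallback sets out from 7 and comes back at 13, and it is intermolecular. Silyl ether 7 would be heated in toluene at 110 °C (or held at 10 kbar at rt) with an excess of 4-methoxybenzyl prop-2-ynoate F1, itself made from propiolic acid 9 and 4-methoxybenzyl alcohol with DCC. "Ortho" regiochemistry and attack anti to the C1 side chain should give 4-methoxybenzyl (1R,2R,7aR)-2-[(tert-butyldimethylsilyl)oxy]-1-[2-(1,3-dioxolan-2-yl)ethyl]-7a-methyl-2,3,5,7a-tetrahydro-1H-indene-7-carboxylate F2. Desilylation with Bu4NF then gives 13, so that steps 5, 6 and 8 fall away.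

Step 9. Facial discrimination in the protonation of the C7 enolate may be insufficient, and thermodynamics cannot be relied on to correct it. The fallback sets out from 11 and comes back at 14, and it replaces protonation control by catalyst-controlled syn-hydrogenation. Saponification of 11 and careful acidification at 0 °C would give (1R,2R,7aR)-1-[2-(1,3-dioxolan-2-yl)ethyl]-2-hydroxy-7a-methyl-2,3,5,7a-tetrahydro-1H-indene-7-carboxylic acid F3. Carboxylate-directed hydrogenation with Ru(OAc)2[(R)-BINAP] or its enantiomer (the ligand that reinforces delivery anti to the angular methyl), H2 (50 bar), MeOH, reduces only the conjugated C6=C7 bond and should give (1R,2R,7R,7aS)-1-[2-(1,3-dioxolan-2-yl)ethyl]-2-hydroxy-7a-methyl-2,3,5,6,7,7a-hexahydro-1H-indene-7-carboxylic acid F4. O-Alkylation with 4-methoxybenzyl chloride and Cs2CO3 in DMF then gives 14.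

Step 11. The peracid may attack the α-carbon C3 instead of C4, or the face anti to the angular methyl. The fallback sets out from 15 and comes back at 31, and it uses steric control followed by inversion. Epoxidation of 15 with mCPBA on the face anti to the angular methyl would give 4-methoxybenzyl (1R,7R,7aS)-3a,4-epoxy-1-[2-(1,3-dioxolan-2-yl)ethyl]-7a-methyl-2-oxooctahydro-1H-indene-7-carboxylate (epoxide oxygen trans to the 7a-methyl group) F5. E1cB opening with Et3N gives the C4 epimer of 17, 4-methoxybenzyl (1R,4R,7R,7aS)-1-[2-(1,3-dioxolan-2-yl)ethyl]-4-hydroxy-7a-methyl-2-oxo-2,4,5,6,7,7a-hexahydro-1H-indene-7-carboxylate F6. Mitsunobu esterification of F6 with acid 29 (PPh3, diisopropyl azodicarboxylate, THF) inverts C4 and gives 31 directly.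

**Further compounds**

F1 | step 7 | 4-methoxybenzyl prop-2-ynoate | C#CC(=O)OCc1ccc(OC)cc1
F2 | step 7 | 4-methoxybenzyl (1R,2R,7aR)-2-[(tert-butyldimethylsilyl)oxy]-1-[2-(1,3-dioxolan-2-yl)ethyl]-7a-methyl-2,3,5,7a-tetrahydro-1H-indene-7-carboxylate | COc1ccc(COC(=O)C2=CCC=C3C[C@@H](O[Si](C)(C)C(C)(C)C)[C@H](CCC4OCCO4)[C@@]23C)cc1
F3 | step 9 | (1R,2R,7aR)-1-[2-(1,3-dioxolan-2-yl)ethyl]-2-hydroxy-7a-methyl-2,3,5,7a-tetrahydro-1H-indene-7-carboxylic acid | OC(=O)C1=CCC=C2C[C@@H](O)[C@H](CCC3OCCO3)[C@@]12C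
F4 | step 9 | (1R,2R,7R,7aS)-1-[2-(1,3-dioxolan-2-yl)ethyl]-2-hydroxy-7a-methyl-2,3,5,6,7,7a-hexahydro-1H-indene-7-carboxylic acid | OC(=O)[C@@H]1CCC=C2C[C@@H](O)[C@H](CCC3OCCO3)[C@@]12C
F5 | step 11 | 4-methoxybenzyl (1R,7R,7aS)-3a,4-epoxy-1-[2-(1,3-dioxolan-2-yl)ethyl]-7a-methyl-2-oxooctahydro-1H-indene-7-carboxylate (epoxide trans to the 7a-methyl group) | COc1ccc(COC(=O)[C@@H]2CC[C@H]3O[C@]34CC(=O)[C@H](CCC5OCCO5)[C@@]24C)cc1
F6 | step 11 | 4-methoxybenzyl (1R,4R,7R,7aS)-1-[2-(1,3-dioxolan-2-yl)ethyl]-4-hydroxy-7a-methyl-2-oxo-2,4,5,6,7,7a-hexahydro-1H-indene-7-carboxylate | COc1ccc(COC(=O)[C@@H]2CC[C@@H](O)C3=CC(=O)[C@H](CCC4OCCO4)[C@@]23C)cc1
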